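C8 (acetate)/C8a (methyl) relayed: 22 ⇐ Luche reduction and acetylation of enone 20, the C8 alcohol being set by the angular methyl on C8a.
Seven-membered ring last: 20 ⇐ six-membered ketone 16 by insertion of one carbon (C7) between C6 and C8 (silyl enol ether, cyclopropanation, FeCl3 opening); regiospecific because C8a is quaternary.
C3a–H/C4–O ⇐ syn hydroboration of C3a=C4; C3 carbinol ⇐ isopropyl addition to a C3 ketone; both steered by the C8a methyl.
Five-membered ring ⇐ Nazarov 4π-electrocyclisation forming C1–C8a. Enabling feature: the ring oxygen sits on C3, flanked by C2 and C3a, so C1=C2–C3(=O)–C3a=C8a is a divinyl ketone; the C8 oxygen next to C8a supplies the controlling stereocentre.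
Divinyl ketone 6 ⇐ 3-bromo-2-methylcyclohex-2-enone ⇐ 2-methylcyclohexane-1,3-dione; one CBS reduction is the only catalyst-set stereocentre; ring order six (bought), five (Nazarov), seven (ring expansion).

Key step: step 5

Remark: locants in the text are those of the target (azulene numbering C1–C3, C3a, C4–C8, C8a) and are kept for the six-membered-ring intermediates, in which C7 is not yet present; the sense of the CBS reduction is assumed to follow the usual large/small-group model.

Step 1
Reactants: 1 2-methylcyclohexane-1,3-dione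
Product: 2 3-bromo-2-methylcyclohex-2-en-1-one
Conditions: PPh3, Br2, Et3N, CH2Cl2, 0 °C to rt
Reagents that add atoms: bromine, BrBr
Why: Deoxybromination of the enol (vinylogous acid) through its oxyphosphonium salt, an Appel-type reaction; no stereocentre is formed.

Step 2
Reactants: 2 3-bromo-2-methylcyclohex-2-en-1-one
Product: 3 (1S)-3-bromo-2-methylcyclohex-2-en-1-ol
Conditions: (3aR)-1-methyl-3,3-diphenyltetrahydro-1H,3H-pyrrolo[1,2-c][1,3,2]oxazaborole ((R)-Me-CBS, 10 mol %), BH3·SMe2, THF, −20 °C; MeOH, aqueous work-up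
Reagents that add atoms: none
Why: CBS reduction in which the fully substituted vinyl carbon acts as the large group and the ring CH2 as the small one, so the (R)-catalyst should give the (S)-carbinol (C8), the only stereocentre set by a catalyst.

Step 3
Reactants: 3 (1S)-3-bromo-2-methylcyclohex-2-en-1-ol
Product: 4 {[(1S)-3-bromo-2-methylcyclohex-2-en-1-yl]oxy}(tert-butyl)diphenylsilane
Conditions: TBDPSCl, imidazole, DMF, rt
Reagents that add atoms: tert-butyl(chloro)diphenylsilane, CC(C)(C)[Si](Cl)(c1ccccc1)c1ccccc1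
Why: Standard silylation; the bulky, acid-stable TBDPS ether should survive BF3 and shield one face of the ring in step 5.

Step 4
Reactants: 4 {[(1S)-3-bromo-2-methylcyclohex-2-en-1-yl]oxy}(tert-butyl)diphenylsilane
Product: 6 1-[(3S)-3-[(tert-butyldiphenylsilyl)oxy]-2-methylcyclohex-1-en-1-yl]prop-2-en-1-one, via vinyllithium 5 (not isolated)
Conditions: t-BuLi (2.1 equiv), THF, −78 °C; then N-methoxy-N-methylprop-2-enamide, −78 °C; cold 1 M HCl quench
Reagents that add atoms: N-methoxy-N-methylprop-2-enamide, C=CC(=O)N(C)OC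
Why: Bromine–lithium exchange followed by Weinreb ketone synthesis, in which the chelated tetrahedral adduct prevents over-addition; the C–Li bond is trans to the silyloxy-bearing carbon across the double bond, so silyl migration is not possible.

Step 5
Reactants: 6 1-[(3S)-3-[(tert-butyldiphenylsilyl)oxy]-2-methylcyclohex-1-en-1-yl]prop-2-en-1-one
Product: 7 (3aS,4S)-4-[(tert-butyldiphenylsilyl)oxy]-3a-methyl-2,3,3a,4,5,6-hexahydro-1H-inden-1-one
Conditions: BF3·OEt2 (1.5 equiv), CH2Cl2, −20 °C to rt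
Reagents that add atoms: none
Why: BF3 coordination to the C3 carbonyl generates the 3-oxidopentadienyl cation spanning C1–C2–C3–C3a–C8a, which undergoes conrotatory 4π electrocyclisation to form the C1–C8a bond and an oxyallyl cation; loss of a C4 proton and protonation at C2 on work-up should give enone 7. The closest known reaction type is the Nazarov cyclisation of 1-cycloalkenyl vinyl ketones, including cases that create an angular methyl-bearing quaternary carbon. The five-membered ring is closed by a thermally allowed pericyclic 4π conrotation, formally 5-endo and not subject to the constraints of polar ring closures. The new quaternary stereocentre C8a is controlled by the C8 silyloxy stereocentre: the OTBDPS group should sit pseudoaxial to avoid allylic strain with the C8a methyl and block one face, so C1 bonds anti to it and methyl and silyloxy end up cis. The step needs this torquoselectivity, secured by the bulk of the silyl ether, and regioselective proton loss toward C4, secured because the more substituted C3a terminus carries more of the positive charge and has hydrogens only on C4 once C8a is quaternary. The C8 ether is allylic only to an electron-poor enone double bond, so its ionisation by the Lewis acid is disfavoured.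

Step 6
Reactants: 7 (3aS,4S)-4-[(tert-butyldiphenylsilyl)oxy]-3a-methyl-2,3,3a,4,5,6-hexahydro-1H-inden-1-one
Product: 8 (1R,3aS,4S)-4-[(tert-butyldiphenylsilyl)oxy]-3a-methyl-1-(propan-2-yl)-2,3,3a,4,5,6-hexahydro-1H-inden-1-ol
Conditions: i-PrMgCl, CeCl3 (anhydrous), THF, −78 °C; aqueous NH4Cl
Reagents that add atoms: isopropylmagnesium chloride, CC(C)[Mg]Cl
Why: 1,2-Addition of an organocerium reagent (which suppresses enolisation, reduction and conjugate addition) to the enone; attack on the face opposite the pseudoaxial C8a methyl, 1,3 to the carbonyl, should place isopropyl trans and hydroxyl cis to that methyl (C3).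

Step 7
Reactants: 8 (1R,3aS,4S)-4-[(tert-butyldiphenylsilyl)oxy]-3a-methyl-1-(propan-2-yl)-2,3,3a,4,5,6-hexahydro-1H-inden-1-ol
Product: 9 (1R,3aS,4S)-4-[(tert-butyldiphenylsilyl)oxy]-3a-methyl-1-(propan-2-yl)-1-[(triethylsilyl)oxy]-2,3,3a,4,5,6-hexahydro-1H-indene
Conditions: TESOTf, 2,6-lutidine, CH2Cl2, −78 to 0 °C
Reagents that add atoms: triethylsilyl trifluoromethanesulfonate, CC[Si](CC)(CC)OS(=O)(=O)C(F)(F)F
Why: Silyl triflate silylation of the hindered tertiary allylic alcohol under basic conditions; it prevents alkoxide-delivered borane and adds bulk to the methyl-bearing face.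

Step 8
Reactants: 9 (1R,3aS,4S)-4-[(tert-butyldiphenylsilyl)oxy]-3a-methyl-1-(propan-2-yl)-1-[(triethylsilyl)oxy]-2,3,3a,4,5,6-hexahydro-1H-indene
Product: 11 (3R,3aS,4S,7S,7aS)-7-[(tert-butyldiphenylsilyl)oxy]-7a-methyl-3-(propan-2-yl)-3-[(triethylsilyl)oxy]octahydro-1H-inden-4-ol, via alkylborane 10 (not isolated)
Conditions: BH3·THF, THF, 0 °C to rt; then NaOH, H2O2, 0 °C
Reagents that add atoms: hydrogen peroxide, OO
Why: Hydroboration–oxidation with boron on the less substituted C4; syn addition to the face opposite the C8a methyl and the C3 silyloxy group (both pseudoaxial on the same face, with isopropyl pseudoequatorial) should set C3a–H and C4–OH cis to each other and trans to the methyl, which gives the trans ring fusion.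

Step 9
Reactants: 11 (3R,3aS,4S,7S,7aS)-7-[(tert-butyldiphenylsilyl)oxy]-7a-methyl-3-(propan-2-yl)-3-[(triethylsilyl)oxy]octahydro-1H-inden-4-ol
Product: 12 (3R,3aS,4S,7S,7aS)-7-[(tert-butyldiphenylsilyl)oxy]-7a-methyl-3-(propan-2-yl)-3-[(triethylsilyl)oxy]octahydro-1H-inden-4-yl 4-methoxybenzoate
Conditions: 4-MeOC6H4COCl, Et3N, DMAP (4-(dimethylamino)pyridine, cat.), CH2Cl2, rt to 40 °C
Reagents that add atoms: 4-methoxybenzoyl chloride, COc1ccc(C(Cl)=O)cc1
Why: Nucleophile-catalysed acylation of the only free hydroxyl group, installing the final C4 ester early.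

Step 10
Reactants: 12 (3R,3aS,4S,7S,7aS)-7-[(tert-butyldiphenylsilyl)oxy]-7a-methyl-3-(propan-2-yl)-3-[(triethylsilyl)oxy]octahydro-1H-inden-4-yl 4-methoxybenzoate
Product: 13 (3R,3aS,4S,7S,7aS)-3,7-dihydroxy-7a-methyl-3-(propan-2-yl)octahydro-1H-inden-4-yl 4-methoxybenzoate
Conditions: Bu4NF, AcOH, THF, 50 °C
Reagents that add atoms: none
Why: Fluoride-mediated cleavage of both silyl ethers, buffered with acetic acid to spare the aryl ester; the hydroxyl groups at C3 (cis to the methyl) and C4 are trans across C3a, so acyl migration is not expected.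

Step 11
Reactants: 13 (3R,3aS,4S,7S,7aS)-3,7-dihydroxy-7a-methyl-3-(propan-2-yl)octahydro-1H-inden-4-yl 4-methoxybenzoate
Product: 14 (3R,3aS,4S,7aS)-3-hydroxy-7a-methyl-7-oxo-3-(propan-2-yl)octahydro-1H-inden-4-yl 4-methoxybenzoate
Conditions: Dess–Martin periodinane, CH2Cl2, 0 °C to rt
Reagents that add atoms: none
Why: Dess–Martin oxidation of the secondary alcohol only (the tertiary one cannot react); the C8 stereocentre has served as relay and is re-created in step 16, and C3a is not epimerisable because it is β to the new ketone.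

Step 12
Reactants: 14 (3R,3aS,4S,7aS)-3-hydroxy-7a-methyl-7-oxo-3-(propan-2-yl)octahydro-1H-inden-4-yl 4-methoxybenzoate
Product: 16 (3R,3aS,4S,7aS)-3-hydroxy-6,7a-dimethyl-7-oxo-3-(propan-2-yl)octahydro-1H-inden-4-yl 4-methoxybenzoate (epimers at C6), via dilithium enolate alkoxide 15 (not isolated)
Conditions: LDA (2.2 equiv), THF, −78 °C; then MeI, DMPU, −78 to −40 °C
Reagents that add atoms: iodomethane, CI
Why: Enolate alkylation on the only enolisable side of the ketone (C8a is quaternary); the new methyl-bearing centre becomes sp2 in step 15, so its configuration is irrelevant.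

Step 13
Reactants: 16 (3R,3aS,4S,7aS)-3-hydroxy-6,7a-dimethyl-7-oxo-3-(propan-2-yl)octahydro-1H-inden-4-yl 4-methoxybenzoate (epimers at C6)
Product: 17 (3R,3aS,4S,7aS)-6,7a-dimethyl-3-(propan-2-yl)-3,7-bis[(trimethylsilyl)oxy]-2,3,3a,4,5,7a-hexahydro-1H-inden-4-yl 4-methoxybenzoate
Conditions: TMSOTf (2.5 equiv), Et3N, CH2Cl2, 0 °C to rt
Reagents that add atoms: trimethylsilyl trifluoromethanesulfonate, C[Si](C)(C)OS(=O)(=O)C(F)(F)F
Why: Soft enolisation and silylation give the only possible silyl enol ether, and the tertiary hydroxyl is silylated at the same time.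

Step 14
Reactants: 17 (3R,3aS,4S,7aS)-6,7a-dimethyl-3-(propan-2-yl)-3,7-bis[(trimethylsilyl)oxy]-2,3,3a,4,5,7a-hexahydro-1H-inden-4-yl 4-methoxybenzoate
Product: 18 siloxycyclopropane formed by CH2 addition across the silyl enol ether double bond of 17 (1-methyl-6-trimethylsilyloxy-bicyclo[4.1.0]heptane unit fused to the cyclopentane; other substituents and stereocentres as in 17)
Conditions: Et2Zn, CH2I2, CH2Cl2, 0 °C to rt
Reagents that add atoms: diiodomethane, ICI
Why: Simmons–Smith (Furukawa) cyclopropanation of the electron-rich silyl enol ether, the only C=C bond present; its facial selectivity is irrelevant because both new centres are destroyed in step 15.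

Step 15
Reactants: 18 siloxycyclopropane
Product: 20 (3R,3aS,4S,8aS)-3-hydroxy-6,8a-dimethyl-8-oxo-3-(propan-2-yl)-1,2,3,3a,4,5,8,8a-octahydroazulen-4-yl 4-methoxybenzoate, via chloro ketone 19 (not isolated)
Conditions: FeCl3, DMF, 0 °C to rt; then NaOAc, MeOH, 65 °C
Reagents that add atoms: none
Why: Saegusa–Ito-type ring expansion in which one-electron oxidation by FeCl3 (trivalent iron) opens the internal cyclopropane bond, the ring-expanded tertiary radical takes up chlorine, and acetate-induced loss of HCl gives the enone with the methyl on the β-carbon, while methanol removes the tertiary silyl ether.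

Step 16
Reactants: 20 (3R,3aS,4S,8aS)-3-hydroxy-6,8a-dimethyl-8-oxo-3-(propan-2-yl)-1,2,3,3a,4,5,8,8a-octahydroazulen-4-yl 4-methoxybenzoate
Product: 21 (3R,3aS,4S,8S,8aS)-3,8-dihydroxy-6,8a-dimethyl-3-(propan-2-yl)-1,2,3,3a,4,5,8,8a-octahydroazulen-4-yl 4-methoxybenzoate
Conditions: NaBH4, CeCl3·7H2O, MeOH, −40 °C
Reagents that add atoms: none
Why: Luche 1,2-reduction; hydride delivery to the face opposite the pseudoaxial C8a methyl should give the C8 alcohol cis to that methyl, as is usual for ketones next to an angular methyl group.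

Step 17
Reactants: 21 (3R,3aS,4S,8S,8aS)-3,8-dihydroxy-6,8a-dimethyl-3-(propan-2-yl)-1,2,3,3a,4,5,8,8a-octahydroazulen-4-yl 4-methoxybenzoate
Product: 22 (3R,3aS,4S,8S,8aS)-8-(acetyloxy)-3-hydroxy-6,8a-dimethyl-3-(propan-2-yl)-1,2,3,3a,4,5,8,8a-octahydroazulen-4-yl 4-methoxybenzoate
Conditions: Ac2O, Et3N, DMAP (cat.), CH2Cl2, 0 °C to rt
Reagents that add atoms: acetic anhydride, CC(=O)OC(C)=O
Why: Nucleophile-catalysed acetylation of the secondary allylic alcohol; the hindered tertiary C3 hydroxyl should not react under these conditions.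

Compound list
1 | 2-methylcyclohexane-1,3-dione | CC1C(=O)CCCC1=O | starting material
2 | 3-bromo-2-methylcyclohex-2-en-1-one | CC1=C(Br)CCCC1=O | intermediate
3 | (1S)-3-bromo-2-methylcyclohex-2-en-1-ol | O[C@H]1CCCC(Br)=C1C | intermediate
4 | {[(1S)-3-bromo-2-methylcyclohex-2-en-1-yl]oxy}(tert-butyl)diphenylsilane | CC(C)(C)[Si](c2ccccc2)(c3ccccc3)O[C@H]1CCCC(Br)=C1C | intermediate
5 | [(3S)-3-[(tert-butyldiphenylsilyl)oxy]-2-methylcyclohex-1-en-1-yl]lithium (not isolated) | CC(C)(C)[Si](c2ccccc2)(c3ccccc3)O[C@H]1CCCC([Li])=C1C | intermediate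
6 | 1-[(3S)-3-[(tert-butyldiphenylsilyl)oxy]-2-methylcyclohex-1-en-1-yl]prop-2-en-1-one | CC(C)(C)[Si](c2ccccc2)(c3ccccc3)O[C@H]1CCCC(C(=O)C=C)=C1C | intermediate
7 | (3aS,4S)-4-[(tert-butyldiphenylsilyl)oxy]-3a-methyl-2,3,3a,4,5,6-hexahydro-1H-inden-1-one (methyl and silyloxy cis) | C2CC[C@H](O[Si](c4ccccc4)(c5ccccc5)C(C)(C)C)[C@@]3(C)CCC(=O)C3=2 | intermediate
8 | (1R,3aS,4S)-4-[(tert-butyldiphenylsilyl)oxy]-3a-methyl-1-(propan-2-yl)-2,3,3a,4,5,6-hexahydro-1H-inden-1-ol (hydroxyl cis to the angular methyl) | C2CC[C@H](O[Si](c4ccccc4)(c5ccccc5)C(C)(C)C)[C@@]3(C)CC[C@@](O)(C(C)C)C3=2 | intermediate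
9 | (1R,3aS,4S)-4-[(tert-butyldiphenylsilyl)oxy]-3a-methyl-1-(propan-2-yl)-1-[(triethylsilyl)oxy]-2,3,3a,4,5,6-hexahydro-1H-indene | C2CC[C@H](O[Si](c4ccccc4)(c5ccccc5)C(C)(C)C)[C@@]3(C)CC[C@@](O[Si](CC)(CC)CC)(C(C)C)C3=2 | intermediate
10 | alkylborane from 9, boron on C4 and hydrogen on C3a, both trans to the angular methyl (not isolated) | B[C@H]2CC[C@H](O[Si](c4ccccc4)(c5ccccc5)C(C)(C)C)[C@@]3(C)CC[C@@](O[Si](CC)(CC)CC)(C(C)C)[C@H]23 | intermediate
11 | (3R,3aS,4S,7S,7aS)-7-[(tert-butyldiphenylsilyl)oxy]-7a-methyl-3-(propan-2-yl)-3-[(triethylsilyl)oxy]octahydro-1H-inden-4-ol (trans-fused) | O[C@H]2CC[C@H](O[Si](c4ccccc4)(c5ccccc5)C(C)(C)C)[C@@]3(C)CC[C@@](O[Si](CC)(CC)CC)(C(C)C)[C@H]23 | intermediate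
12 | (3R,3aS,4S,7S,7aS)-7-[(tert-butyldiphenylsilyl)oxy]-7a-methyl-3-(propan-2-yl)-3-[(triethylsilyl)oxy]octahydro-1H-inden-4-yl 4-methoxybenzoate | COc1ccc(C(=O)O[C@H]2CC[C@H](O[Si](c4ccccc4)(c5ccccc5)C(C)(C)C)[C@@]3(C)CC[C@@](O[Si](CC)(CC)CC)(C(C)C)[C@H]23)cc1 | intermediate
13 | (3R,3aS,4S,7S,7aS)-3,7-dihydroxy-7a-methyl-3-(propan-2-yl)octahydro-1H-inden-4-yl 4-methoxybenzoate | COc1ccc(C(=O)O[C@H]2CC[C@H](O)[C@@]3(C)CC[C@@](O)(C(C)C)[C@H]23)cc1 | intermediate
14 | (3R,3aS,4S,7aS)-3-hydroxy-7a-methyl-7-oxo-3-(propan-2-yl)octahydro-1H-inden-4-yl 4-methoxybenzoate | COc1ccc(C(=O)O[C@H]2CCC(=O)[C@@]3(C)CC[C@@](O)(C(C)C)[C@H]23)cc1 | intermediate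
15 | dilithium enolate alkoxide of 14 (not isolated) | COc1ccc(C(=O)O[C@H]2CC=C(O[Li])[C@@]3(C)CC[C@@](O[Li])(C(C)C)[C@H]23)cc1 | intermediate
16 | (3R,3aS,4S,7aS)-3-hydroxy-6,7a-dimethyl-7-oxo-3-(propan-2-yl)octahydro-1H-inden-4-yl 4-methoxybenzoate (epimers at C6) | COc1ccc(C(=O)O[C@H]2CC(C)C(=O)[C@@]3(C)CC[C@@](O)(C(C)C)[C@H]23)cc1 | intermediate
17 | (3R,3aS,4S,7aS)-6,7a-dimethyl-3-(propan-2-yl)-3,7-bis[(trimethylsilyl)oxy]-2,3,3a,4,5,7a-hexahydro-1H-inden-4-yl 4-methoxybenzoate | COc1ccc(C(=O)O[C@H]2CC(C)=C(O[Si](C)(C)C)[C@@]3(C)CC[C@@](O[Si](C)(C)C)(C(C)C)[C@H]23)cc1 | intermediate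
18 | siloxycyclopropane: CH2 bridge across the former enol ether carbons of 17 (cyclopropane carbons carry methyl and trimethylsilyloxy; configuration of the cyclopropane unspecified) | COc1ccc(C(=O)O[C@H]2CC3(C)CC3(O[Si](C)(C)C)[C@@]4(C)CC[C@@](O[Si](C)(C)C)(C(C)C)[C@H]24)cc1 | intermediate
19 | (3R,3aS,4S,8aS)-6-chloro-6,8a-dimethyl-8-oxo-3-(propan-2-yl)-3-[(trimethylsilyl)oxy]decahydroazulen-4-yl 4-methoxybenzoate (not isolated; C6 unspecified) | COc1ccc(C(=O)O[C@H]2CC(C)(Cl)CC(=O)[C@@]3(C)CC[C@@](O[Si](C)(C)C)(C(C)C)[C@H]23)cc1 | intermediate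
20 | (3R,3aS,4S,8aS)-3-hydroxy-6,8a-dimethyl-8-oxo-3-(propan-2-yl)-1,2,3,3a,4,5,8,8a-octahydroazulen-4-yl 4-methoxybenzoate | COc1ccc(C(=O)O[C@H]2CC(C)=CC(=O)[C@@]3(C)CC[C@@](O)(C(C)C)[C@H]23)cc1 | intermediate
21 | (3R,3aS,4S,8S,8aS)-3,8-dihydroxy-6,8a-dimethyl-3-(propan-2-yl)-1,2,3,3a,4,5,8,8a-octahydroazulen-4-yl 4-methoxybenzoate | COc1ccc(C(=O)O[C@H]2CC(C)=C[C@H](O)[C@@]3(C)CC[C@@](O)(C(C)C)[C@H]23)cc1 | intermediate
22 | (3R,3aS,4S,8S,8aS)-8-(acetyloxy)-3-hydroxy-6,8a-dimethyl-3-(propan-2-yl)-1,2,3,3a,4,5,8,8a-octahydroazulen-4-yl 4-methoxybenzoate | COc1ccc(C(=O)O[C@H]2CC(C)=C[C@H](OC(C)=O)[C@@]3(C)CC[C@@](O)(C(C)C)[C@H]23)cc1 | target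

Total step count: 17. Longest linear sequence: 17 steps from 2-methylcyclohexane-1,3-dione; all other inputs are commercial reagents.

Steps most likely to fail

Step 5 (Nazarov cyclisation). The oxyallyl cation may lose a proton from C2 instead of C4, or the enone may isomerise under the Lewis acid, so that the double bond does not end up between C3a and C4. The fallback sets out from 6 and comes back at 7. BF3·OEt2 in the presence of Et3SiH (interrupted, reductive Nazarov cyclisation) should intercept the oxyallyl cation with hydride and give, after hydrolysis of the silyl enol ether, the saturated hydrindanone F1. Soft enolisation (TMSOTf, Et3N) to the more substituted silyl enol ether F2 and Saegusa–Ito oxidation with Pd(OAc)2 in MeCN, for which only C4 offers a β-hydrogen, should then place the double bond unambiguously and deliver 7.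

Step 8 (hydroboration). Borane may add with poor facial selectivity, or from the methyl-bearing face if the isopropyl group shields the other one, which would give the cis-fused epimer.

Step 15 (oxidative ring expansion). Under FeCl3 the tertiary silyl ether or alcohol may ionise, or the cyclopropyloxy radical may fragment toward the quaternary carbon instead of opening the three-membered ring. The fallback sets out from 16 and comes back at 20. BF3·OEt2-promoted homologation with trimethylsilyldiazomethane, in which the less substituted, methyl-bearing α-carbon should migrate, followed by a protodesilylating work-up, should give the cycloheptanone F3. Dehydrogenation with 2-iodoxybenzoic acid (IBX) in DMSO at 70 °C, possible only toward C7, then gives 20.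

Further compounds
F1 | step 5 | (3aS,4S)-4-[(tert-butyldiphenylsilyl)oxy]-3a-methyloctahydro-1H-inden-1-one (either configuration at the ring-fusion CH) | C2CC[C@H](O[Si](c4ccccc4)(c5ccccc5)C(C)(C)C)[C@@]3(C)CCC(=O)C32
F2 | step 5 | tert-butyl{[(3aS,4S)-3a-methyl-1-[(trimethylsilyl)oxy]-3,3a,4,5,6,7-hexahydro-2H-inden-4-yl]oxy}diphenylsilane | C2CC[C@H](O[Si](c4ccccc4)(c5ccccc5)C(C)(C)C)[C@@]3(C)CCC(O[Si](C)(C)C)=C32
F3 | step 15 | (3R,3aS,4S,8aS)-3-hydroxy-6,8a-dimethyl-8-oxo-3-(propan-2-yl)decahydroazulen-4-yl 4-methoxybenzoate (epimers at C6) | COc1ccc(C(=O)O[C@H]2CC(C)CC(=O)[C@@]3(C)CC[C@@](O)(C(C)C)[C@H]23)cc1
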